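Ring D is handled as a folded polyketide rather than as an arene to be substituted. In its non-aromatic triketo form the ring carbon that holds flavan C4 is flanked by two C=O carbons, as is the α-carbon of a substituted β-keto ester, and the carbon that holds the dodecanoyl group is a tricarbonyl methine. Breaking the ring bond from this methine to the carbonyl next to the flavanyl-bearing carbon gives an open-chain methyl 2-(2,4-cis-flavan-4-yl)-3,5,7-trioxooctadecanoate, phenols of rings A and B benzylated. A single base-induced Claisen closure (chain C6 to ester C1) re-forms that bond, closes and aromatises ring D, and leaves acyl chain and three hydroxyls in place. C2 and C4 are set earlier.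

Key step: step 9

Assumption: the (R)-configured biaryl diphosphine is taken to give the 2R flavanone, by analogy with Hayashi–Miyaura additions to cyclic enones; if the sense proves opposite, the antipodal ligand is used.

Remarks on the design
- Stereochemistry: the target is (2R,4R), with ring B and ring D cis on the pyran ring, so the flavanone must be 2R. The CIP label of C4 reads S at the acetate, malonate and polyketone stages. It reads R once ring D is aromatic, only because ring D then outranks C4a; the geometry never changes.
- Chain assembly: the polyketone is made by joining chain C3 to C4, from a malonyl chloride and a diketone dianion.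
  - A C3 acyl donor that already carries the C5 and C7 carbonyls collapses to a 2-pyranone.
  - The enol ether of that pyranone has acidic side-chain hydrogens that can quench an ester enolate.
  - Its later unmasking would need acid, which endangers the benzylic C2–O1 bond.
  - The chosen union gives the free triketo ester directly.
- The benzyl ethers must outlast the alkene reduction. A homogeneous catalyst is therefore used in step 5, and Pd/C only in the last step.

Step 1
Reactants: 1 7-hydroxy-4H-chromen-4-one
Product: 2 7-benzyloxy-4H-chromen-4-one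
Conditions: BnBr, K2CO3, acetone, reflux
Reagents that add atoms: benzyl bromide, BrCc1ccccc1
Why: Williamson ether synthesis on the only acidic hydroxyl; carbonate is basic enough for the 7-OH (a vinylogous acid) yet does not open the pyranone ring.

Step 2
Reactants: 2 7-benzyloxy-4H-chromen-4-one; 3 4-benzyloxyphenylboronic acid
Product: 4 (2R)-7-benzyloxy-2-(4-benzyloxyphenyl)chroman-4-one
Conditions: [Rh(OH)(cod)]2 (1.5 mol %), (R)-MeO-F12-BIPHEP (3.3 mol %), toluene/H2O, 20 °C
Reagents that add atoms: none
Why: Hayashi–Miyaura rhodium-catalysed asymmetric 1,4-addition of an arylboronic acid to a chromone, a documented entry to enantioenriched flavanones: the chiral diphosphine decides which enone face the aryl–rhodium species inserts into and thereby sets C2 as R, and the almost neutral, cool medium avoids retro-oxa-Michael racemisation and 1,2-addition.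

Step 3
Reactants: 4 (2R)-7-benzyloxy-2-(4-benzyloxyphenyl)chroman-4-one; 5 methyl bromoacetate
Product: 7 methyl 2-[(2R)-7-benzyloxy-2-(4-benzyloxyphenyl)-4-hydroxychroman-4-yl]acetate (C4 epimers), via bromozinc ester enolate 6 (not isolated)
Conditions: 5, Zn dust (Me3SiCl-activated), THF, 40 °C; then 4, 0 °C → rt; H2O, Celite
Reagents that add atoms: none
Why: Reformatsky reaction: the weakly basic zinc enolate adds to the C4 carbonyl instead of enolising it, so the ring does not open to the chalcone and C2 keeps its configuration, while the new carbinol centre at C4 may form as a mixture because step 4 erases it.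

Step 4
Reactants: 7 methyl 2-[(2R)-7-benzyloxy-2-(4-benzyloxyphenyl)-4-hydroxychroman-4-yl]acetate
Product: 8 methyl 2-[(2R)-7-benzyloxy-2-(4-benzyloxyphenyl)-2H-chromen-4-yl]acetate
Conditions: p-TsOH·H2O (2 mol %), 4 Å MS, toluene, rt
Reagents that add atoms: none
Why: Acid-catalysed E1 dehydration: the tertiary carbinol ionises with a trace of acid because the C4 cation is stabilised by O1 (ortho) and the 7-benzyloxy group (para), reversible protonation channels any exocyclic alkylidene isomer into the endocyclic 2H-chromene that is free of peri strain, and the low acid loading leaves the C2–O1 bond and hence C2 untouched.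

Step 5
Reactants: 8 methyl 2-[(2R)-7-benzyloxy-2-(4-benzyloxyphenyl)-2H-chromen-4-yl]acetate
Product: 9 methyl 2-[(2R,4S)-7-benzyloxy-2-(4-benzyloxyphenyl)chroman-4-yl]acetate (2,4-cis)
Conditions: H2 (5 bar), [Ir(cod)(PCy3)(py)]PF6 (3 mol %), CH2Cl2, rt
Reagents that add atoms: none
Why: Homogeneous iridium-catalysed hydrogenation of a trisubstituted alkene, which unlike Pd/C cleaves neither aryl benzyl ethers nor the allylic C2–O1 bond; ring B on the allylic carbon C2 blocks one face, both hydrogens arrive anti to it, and the acetate arm at C4 therefore ends cis to ring B (4S).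

Step 6
Reactants: 9 methyl 2-[(2R,4S)-7-benzyloxy-2-(4-benzyloxyphenyl)chroman-4-yl]acetate
Product: 11 2-[(2R,4S)-7-benzyloxy-2-(4-benzyloxyphenyl)chroman-4-yl]-3-methoxy-3-oxopropanoic acid (epimers at the malonyl carbon), via lithium ester enolate 10 (not isolated)
Conditions: LiN(i-Pr)2, THF, −78 °C; CO2 (g), −78 → 0 °C; cold 1 M HCl
Reagents that add atoms: carbon dioxide, O=C=O
Why: Carboxylation of an ester lithium enolate with CO2 to a malonic half ester; the new malonyl centre forms as an epimer mixture, which is harmless because it becomes an sp2 carbon of ring D, and C2 and C4 of the flavan carry no acidic hydrogen.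

Step 7
Reactants: 12 pentane-2,4-dione; 13 1-bromodecane
Product: 15 pentadecane-2,4-dione, via sodium lithium dianion 14 (not isolated)
Conditions: NaH, THF, 0 °C; n-BuLi, 0 °C; 13, 0 °C → rt; 1 M HCl
Reagents that add atoms: none
Why: Terminal (γ) alkylation of a 1,3-diketone dianion: the last-formed methyl carbanion is far more nucleophilic than the delocalised central enolate and displaces bromide from the primary halide in an SN2 reaction.

Step 8
Reactants: 11 2-[(2R,4S)-7-benzyloxy-2-(4-benzyloxyphenyl)chroman-4-yl]-3-methoxy-3-oxopropanoic acid; 15 pentadecane-2,4-dione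
Product: 18 methyl 2-[(2R,4S)-7-benzyloxy-2-(4-benzyloxyphenyl)chroman-4-yl]-3,5,7-trioxooctadecanoate (chain C2 epimers; keto–enol mixture), via malonyl chloride 16 (not isolated), via diketone dianion 17 (not isolated)
Conditions: (a) 11, Me2C=C(Cl)NMe2, THF, 0 °C; (b) 15 (3.5 equiv), NaH then n-BuLi, THF, 0 °C; (c) solution (a) into (b), −78 °C; AcOH quench; surplus 15 recovered
Reagents that add atoms: none
Why: γ-Acylation of a 1,3-diketone dianion by an acid chloride: the second deprotonation of 15 occurs at the methyl rather than the methylene terminus, the carbanion takes up 16 either directly or, after loss of the acidic malonyl hydrogen and chloride, as the carbomethoxyketene, both paths giving the same enolate of 18, and the surplus of cheap 17 absorbs the acidic hydrogens, while the neutral acid-chloride formation and the AcOH quench keep the flavan away from strong acid.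

Step 9
Reactants: 18 methyl 2-[(2R,4S)-7-benzyloxy-2-(4-benzyloxyphenyl)chroman-4-yl]-3,5,7-trioxooctadecanoate
Product: 20 1-{3-[(2R,4R)-7-benzyloxy-2-(4-benzyloxyphenyl)chroman-4-yl]-2,4,6-trihydroxyphenyl}dodecan-1-one, via cyclic triketone tautomer 19 (not isolated)
Conditions: Mg(OMe)2 (4 equiv), MeOH/THF, rt → 50 °C; cold 0.5 M HCl
Reagents that add atoms: none
Why: Methoxide and magnesium convert 18 into chelated enolates of the C3/C5/C7 triketone; the carbanion at C6, flanked by C5 and C7, adds to the ester carbonyl C1, methoxide leaves, and the resulting 2-acylcyclohexane-1,3,5-trione 19 tautomerises at once to the aromatic triol, whose deprotonation makes the sequence irreversible. The closest known reaction type is the biomimetic intramolecular Claisen (Dieckmann-type) cyclisation of 3,5,7-trioxo esters to acylphloroglucinols in methanolic base. Ring D closes in the 6-exo-trig mode (C1–C6 bond, carbonyl oxygen outside the new ring). No stereocentre is created: the epimeric chain C2 becomes an sp2 ring carbon, while flavan C2 and C4 carry neither an acidic hydrogen nor a leaving group here, and with 4'-O and 7-O benzylated no quinone methide can form. The step needs Claisen closure to beat aldol closure, lactonisation and retro-Claisen cleavage: an aldol of C2 onto C7 would give a quaternary carbon that cannot aromatise and so reverts, the bulky flavanyl group disfavours enolisation at C2 and keeps the ester electrophilic, and C8 is not deprotonated while C7 is part of an enolate. Lactonisation to a 2-pyranone and ester exchange are reversible or degenerate in methanol/methoxide, water is excluded so that the ester is not saponified, and only the aromatic product is a thermodynamic sink.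

Step 10
Reactants: 20 1-{3-[(2R,4R)-7-benzyloxy-2-(4-benzyloxyphenyl)chroman-4-yl]-2,4,6-trihydroxyphenyl}dodecan-1-one
Product: 21 1-{2,4,6-trihydroxy-3-[(2R,4R)-7-hydroxy-2-(4-hydroxyphenyl)chroman-4-yl]phenyl}dodecan-1-one (target)
Conditions: H2 (1 atm), 10% Pd/C, THF/MeOH, rt
Reagents that add atoms: none
Why: Catalytic hydrogenolysis of the two aryl benzyl ethers under neutral conditions; the hydrogen-bonded aryl ketone, the C2–O1 bond and the C4–ring D bond are not reduced at 1 atm and room temperature, and the absence of acid or base prevents epimerisation at C2 through a quinone methide once the 4'-hydroxyl is free.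

Compound list
1 | 7-hydroxy-4H-chromen-4-one | O=c1ccoc2cc(O)ccc12 | starting material
2 | 7-benzyloxy-4H-chromen-4-one | O=c1ccoc2cc(OCc3ccccc3)ccc12 | intermediate
3 | 4-benzyloxyphenylboronic acid | OB(O)c1ccc(OCc2ccccc2)cc1 | starting material
4 | (2R)-7-benzyloxy-2-(4-benzyloxyphenyl)chroman-4-one | O=C1C[C@H](c2ccc(OCc3ccccc3)cc2)Oc2cc(OCc3ccccc3)ccc12 | intermediate
5 | methyl bromoacetate | COC(=O)CBr | starting material
6 | bromo(2-methoxy-2-oxoethyl)zinc | COC(=O)C[Zn]Br | intermediate
7 | methyl 2-[(2R)-7-benzyloxy-2-(4-benzyloxyphenyl)-4-hydroxychroman-4-yl]acetate (C4 epimers) | COC(=O)CC1(O)C[C@H](c2ccc(OCc3ccccc3)cc2)Oc2cc(OCc3ccccc3)ccc21 | intermediate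
8 | methyl 2-[(2R)-7-benzyloxy-2-(4-benzyloxyphenyl)-2H-chromen-4-yl]acetate | COC(=O)CC1=C[C@H](c2ccc(OCc3ccccc3)cc2)Oc2cc(OCc3ccccc3)ccc21 | intermediate
9 | methyl 2-[(2R,4S)-7-benzyloxy-2-(4-benzyloxyphenyl)chroman-4-yl]acetate (2,4-cis) | COC(=O)C[C@@H]1C[C@H](c2ccc(OCc3ccccc3)cc2)Oc2cc(OCc3ccccc3)ccc21 | intermediate
10 | lithium enolate of 9 | [Li+].COC([O-])=C[C@@H]1C[C@H](c2ccc(OCc3ccccc3)cc2)Oc2cc(OCc3ccccc3)ccc21 | intermediate
11 | 2-[(2R,4S)-7-benzyloxy-2-(4-benzyloxyphenyl)chroman-4-yl]-3-methoxy-3-oxopropanoic acid (epimers at the malonyl carbon) | COC(=O)C(C(=O)O)[C@@H]1C[C@H](c2ccc(OCc3ccccc3)cc2)Oc2cc(OCc3ccccc3)ccc21 | intermediate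
12 | pentane-2,4-dione | CC(=O)CC(C)=O | starting material
13 | 1-bromodecane | CCCCCCCCCCBr | starting material
14 | sodium lithium 1,3-dianion of pentane-2,4-dione | [Na+].[Li+].[CH2-]C(=O)C=C(C)[O-] | intermediate
15 | pentadecane-2,4-dione | CCCCCCCCCCCC(=O)CC(C)=O | intermediate
16 | methyl 2-[(2R,4S)-7-benzyloxy-2-(4-benzyloxyphenyl)chroman-4-yl]-3-chloro-3-oxopropanoate | COC(=O)C(C(Cl)=O)[C@@H]1C[C@H](c2ccc(OCc3ccccc3)cc2)Oc2cc(OCc3ccccc3)ccc21 | intermediate
17 | sodium lithium 1,3-dianion of pentadecane-2,4-dione (carbanion at C1) | [Na+].[Li+].[CH2-]C(=O)C=C([O-])CCCCCCCCCCC | intermediate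
18 | methyl 2-[(2R,4S)-7-benzyloxy-2-(4-benzyloxyphenyl)chroman-4-yl]-3,5,7-trioxooctadecanoate (chain C2 epimers) | CCCCCCCCCCCC(=O)CC(=O)CC(=O)C(C(=O)OC)[C@@H]1C[C@H](c2ccc(OCc3ccccc3)cc2)Oc2cc(OCc3ccccc3)ccc21 | intermediate
19 | 2-dodecanoyl-4-[(2R,4S)-7-benzyloxy-2-(4-benzyloxyphenyl)chroman-4-yl]cyclohexane-1,3,5-trione | CCCCCCCCCCCC(=O)C1C(=O)CC(=O)C([C@@H]2C[C@H](c3ccc(OCc4ccccc4)cc3)Oc3cc(OCc4ccccc4)ccc32)C1=O | intermediate
20 | 1-{3-[(2R,4R)-7-benzyloxy-2-(4-benzyloxyphenyl)chroman-4-yl]-2,4,6-trihydroxyphenyl}dodecan-1-one | CCCCCCCCCCCC(=O)c1c(O)cc(O)c([C@@H]2C[C@H](c3ccc(OCc4ccccc4)cc3)Oc3cc(OCc4ccccc4)ccc32)c1O | intermediate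
21 | 1-{2,4,6-trihydroxy-3-[(2R,4R)-7-hydroxy-2-(4-hydroxyphenyl)chroman-4-yl]phenyl}dodecan-1-one | CCCCCCCCCCCC(=O)c1c(O)cc(O)c([C@@H]2C[C@H](c3ccc(O)cc3)Oc3cc(O)ccc32)c1O | target

Total step count: 10. Longest linear sequence: 9 steps (1–6, 8, 9, 10).

Steps most likely to fail

1. Step 9. The chain may fold the wrong way, either by lactonisation through the C5 enolate oxygen or by an aldol mode. It may also be cut by retro-Claisen attack of methoxide before the hindered ester carbonyl is reached.
Fallback, setting out from 9 and 13 and rejoining the route at 21: the free triketone is replaced by a partly masked chain that is already folded. Commercial 4-hydroxy-6-methyl-2H-pyran-2-one is doubly deprotonated (n-BuLi, 2 equiv, THF) and alkylated at its methyl carbanion by 13 to give 4-hydroxy-6-undecyl-2H-pyran-2-one F1. A Mitsunobu reaction with benzyl alcohol turns this into 4-benzyloxy-6-undecyl-2H-pyran-2-one F2. Enolate 10, made from 9 as in step 6, attacks the lactone carbonyl of F2 and opens the ring to methyl (4E)-5-benzyloxy-2-[(2R,4S)-7-benzyloxy-2-(4-benzyloxyphenyl)chroman-4-yl]-3,7-dioxooctadec-4-enoate F3. In F3 the former ring double bond holds chain C3 and C6 cis, the C5 oxygen can no longer lactonise, and C4 can no longer be deprotonated. KOt-Bu in THF closes C6 onto C1 to 1-{6-benzyloxy-3-[(2R,4R)-7-benzyloxy-2-(4-benzyloxyphenyl)chroman-4-yl]-2,4-dihydroxyphenyl}dodecan-1-one F4. The conditions of step 10 then remove all three benzyl groups.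

2. Step 8. Proton transfer from the malonyl position and self-reaction of the derived ketene may outrun C-acylation, and enolates of the product may be acylated again.
Fallback, setting out from 15 and 16 and rejoining at 18: the strongly basic dianion is replaced by a neutral masked dianion. Compound 15 is silylated (Me3SiCl, Et3N) to 4-(trimethylsilyloxy)pentadec-3-en-2-one F5. This is deprotonated at the methyl group with LiN(i-Pr)2 at −78 °C and silylated again to 2,4-bis(trimethylsilyloxy)pentadeca-1,3-diene F6. The CH2 terminus of the diene is acylated by 16 in CH2Cl2 (−78 → 20 °C, no base, no Lewis acid), and aqueous work-up strips the silyl groups to give 18. Any diene isomer enolised towards the undecyl chain has a substituted, slower terminus, and the diene is used in excess.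

3. Step 5. Facial discrimination may be incomplete, or turnover on the hindered trisubstituted alkene may be slow.
Fallback, setting out from 7 and rejoining at 9 (step 4 is bypassed): catalytic hydrogenation is replaced by ionic reduction. Et3SiH with BF3·OEt2 (1.1 equiv) in CH2Cl2 at −78 °C ionises only the very labile tertiary carbinol. Hydride then enters the planar C4 cation along the pseudo-axial trajectory anti to ring B, the same sense in which nucleophiles add to flavan-4-yl cations. The acetate arm is thereby left equatorial and cis to ring B.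

Further compounds
F1 | step 9 | 4-hydroxy-6-undecyl-2H-pyran-2-one | CCCCCCCCCCCc1cc(O)cc(=O)o1
F2 | step 9 | 4-benzyloxy-6-undecyl-2H-pyran-2-one | CCCCCCCCCCCc1cc(OCc2ccccc2)cc(=O)o1
F3 | step 9 | methyl (4E)-5-benzyloxy-2-[(2R,4S)-7-benzyloxy-2-(4-benzyloxyphenyl)chroman-4-yl]-3,7-dioxooctadec-4-enoate | CCCCCCCCCCCC(=O)C/C(OCc1ccccc1)=C\C(=O)C(C(=O)OC)[C@@H]1C[C@H](c2ccc(OCc3ccccc3)cc2)Oc2cc(OCc3ccccc3)ccc21
F4 | step 9 | 1-{6-benzyloxy-3-[(2R,4R)-7-benzyloxy-2-(4-benzyloxyphenyl)chroman-4-yl]-2,4-dihydroxyphenyl}dodecan-1-one | CCCCCCCCCCCC(=O)c1c(OCc2ccccc2)cc(O)c([C@@H]2C[C@H](c3ccc(OCc4ccccc4)cc3)Oc3cc(OCc4ccccc4)ccc32)c1O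
F5 | step 8 | 4-(trimethylsilyloxy)pentadec-3-en-2-one | CCCCCCCCCCCC(O[Si](C)(C)C)=CC(C)=O
F6 | step 8 | 2,4-bis(trimethylsilyloxy)pentadeca-1,3-diene | CCCCCCCCCCCC(O[Si](C)(C)C)=CC(=C)O[Si](C)(C)C
F0 | step 5 | none | none
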